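Flavanone numbering is used. Ring C is cut at the aryl ketone bond C4–C4a and, in the same operation, at O1–C8a, so that ring A enters as the aryne C4a≡C8a. Fluoride releases this aryne and a C2 alkoxide together: the C5 oxygen of ring A polarises the triple bond, O1 adds at C8a, and the C4a carbanion closes ring C on the C4 lactone carbonyl. The precursor is an anti glycolate aldol adduct in which O3 and C4 are locked in a chiral 1,4-dioxan-2-one, a temporary ring that sets C2 and C3, activates C4 and unravels on cyclisation. After the aldol no bond at C2 or C3 is broken.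

Key step: step 7

Assumption: dioxanone 14 (the butane-2,3-diacetal of glycolic acid) is treated as a purchasable chiral glycolate equivalent, and its enolate is taken to react on the face opposite the axial C5 methoxy group. This is the basis for choosing the (5S,6S) enantiomer.

Step 1
Reactants: 1 phloroglucinol (benzene-1,3,5-triol)
Product: 2 3,5-bis(methoxymethoxy)phenol
Conditions: MOMCl (2 equiv), i-Pr2NEt (2 equiv), THF/DMF, 0 °C to rt
Reagents that add atoms: chloromethyl methyl ether (MOMCl), COCCl
Why: Williamson-type O-alkylation of the symmetric triol with the hard electrophile MOMCl, in which two equivalents should make the bis-ether the main component while the mono- and tris-ethers are separable and can be recycled.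

Step 2
Reactants: 2 3,5-bis(methoxymethoxy)phenol
Product: 3 3,5-bis(methoxymethoxy)phenyl N-isopropylcarbamate
Conditions: i-PrNCO, Et3N (cat.), CH2Cl2, rt
Reagents that add atoms: isopropyl isocyanate, CC(C)N=C=O
Why: Base-catalysed addition of the phenol to the isocyanate gives the N–H carbamate, which later serves as the strongest ortho director on the ring and can be removed under mild E1cB conditions.

Step 3
Reactants: 3 3,5-bis(methoxymethoxy)phenyl N-isopropylcarbamate
Product: 9 3,5-bis(methoxymethoxy)-2-(3-methylbut-2-enyl)-6-(trimethylsilyl)phenyl N-isopropylcarbamate, via N-silyl carbamate 4 (not isolated), via aryllithium 5 (not isolated), via arylsilane 6 (not isolated), via aryllithium 7 (not isolated), via N-silyl prenyl arene 8 (not isolated)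
Conditions: TBSOTf, TMEDA, Et2O, 0 °C to rt; n-BuLi (2.1 equiv), TMEDA, −78 °C; TMSCl (1.1 equiv); n-BuLi (1.2 equiv), −78 °C; CuBr·SMe2 (10 mol %), prenyl bromide, −78 to −20 °C; aq NH4Cl work-up
Reagents that add atoms: chlorotrimethylsilane (TMSCl), C[Si](C)(C)Cl; prenyl bromide (1-bromo-3-methylbut-2-ene), CC(C)=CCBr; tert-butyldimethylsilyl triflate (TBSOTf; its silyl group stays only in 4 to 8), CC(C)(C)[Si](C)(C)OS(=O)(=O)C(F)(F)F
Why: Iterative directed ortho metalation: the carbamate, masked in situ as its N-silyl derivative, outranks the MOM ethers as director so that both lithiations occur at the two positions flanked by carbamate and OMOM, silicon is introduced first so that no benzylic-allylic C–H is present during a lithiation, and the second aryllithium displaces prenyl bromide at its primary carbon under copper catalysis.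

Step 4
Reactants: 9 3,5-bis(methoxymethoxy)-2-(3-methylbut-2-enyl)-6-(trimethylsilyl)phenyl N-isopropylcarbamate
Product: 11 3,5-bis(methoxymethoxy)-2-(3-methylbut-2-enyl)-6-(trimethylsilyl)phenyl trifluoromethanesulfonate, via silyl phenol 10 (not isolated)
Conditions: DBU, Et2NH, MeCN, 40 °C; then PhNTf2, rt
Reagents that add atoms: N-phenylbis(trifluoromethanesulfonimide) (PhNTf2), O=S(=O)(N(c1ccccc1)S(=O)(=O)C(F)(F)F)C(F)(F)F
Why: DBU triggers E1cB loss of isopropyl isocyanate (trapped by Et2NH as the urea) and the hindered phenoxide is triflated in the same flask by PhNTf2, an acid-free sequence that spares the protodesilylation-prone arylsilane, the MOM ethers and the prenyl group.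

Step 5
Reactants: 12 3-bromo-4-methoxybenzaldehyde
Product: 13 4-methoxy-3-(3-methylbut-2-enyl)benzaldehyde
Conditions: Bu3SnCH2CH=CMe2, Pd(PPh3)4 (5 mol %), DMF, 100 °C
Reagents that add atoms: tributyl(3-methylbut-2-enyl)stannane, CCCC[Sn](CCCC)(CCCC)CC=C(C)C
Why: Stille coupling: oxidative addition of the aryl bromide to zerovalent palladium, transmetalation of the allylic stannane and reductive elimination at the less hindered primary terminus should give the linear prenyl arene without touching the aldehyde.

Step 6
Reactants: 13 4-methoxy-3-(3-methylbut-2-enyl)benzaldehyde; 14 (5S,6S)-5,6-dimethoxy-5,6-dimethyl-1,4-dioxan-2-one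
Product: 17 (3R,5S,6S)-5,6-dimethoxy-3-{(R)-[4-methoxy-3-(3-methylbut-2-enyl)phenyl](trimethylsilyloxy)methyl}-5,6-dimethyl-1,4-dioxan-2-one, via lithium enolate 15 (not isolated), via lithium aldolate 16 (not isolated)
Conditions: LiN(SiMe3)2, THF, −78 °C; 13; then TMSCl, −78 to −40 °C
Reagents that add atoms: chlorotrimethylsilane (TMSCl), C[Si](C)(C)Cl
Why: Lithium enolate aldol addition: the ring-locked E enolate reacts through a closed chair transition state to give the anti 2,3-dioxygenated adduct, the axial C5 methoxy group of the diacetal blocks one enolate face and so sets flavanone C3 as R and, through the chair, C2 as R, and TMSCl traps the aldolate before it can revert.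

Step 7
Reactants: 11 3,5-bis(methoxymethoxy)-2-(3-methylbut-2-enyl)-6-(trimethylsilyl)phenyl trifluoromethanesulfonate; 17 the silylated anti aldol adduct
Product: 23 (2R,3R)-3-{[(2S)-2-methoxy-3-oxobutan-2-yl]oxy}-5,7-bis(methoxymethoxy)-2-[4-methoxy-3-(3-methylbut-2-enyl)phenyl]-8-(3-methylbut-2-enyl)chroman-4-one, via alkoxide 18 (not isolated), via aryne 19 (not isolated), via C4a carbanion 20 (not isolated), via tricyclic alkoxide 21 (not isolated), via hemiketal alkoxide 22 (not isolated)
Conditions: 11 (1.3 equiv), Bu4N[Ph3SiF2] (slow addition), THF, −20 °C to rt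
Reagents that add atoms: none
Why: Proposed new method: fluoride (and then the methoxide released later, so that one equivalent suffices and the medium ends neutral) strips the O–SiMe3 group of 17 to alkoxide 18 and the C–SiMe3 group of 11 to aryne 19; 18 adds through oxygen to C8a, the resulting C4a carbanion 20 attacks the lactone carbonyl C4, and the tricyclic alkoxide 21 unravels by expelling the diacetal oxygen (22) and then methoxide to give 23. The closest known reaction type is the tandem nucleophilic addition–intramolecular acyl capture of arynes (xanthones from salicylate esters, acridones from anthranilates, dihydroquinolinones from beta-lactams), which has not been shown for an aliphatic beta-hydroxy lactone. Ring C closes in a 6-exo-trig mode (C4a onto C4), and the temporary dioxanone ring is opened in the same event. No lasting stereocenter is created: C2 and C3 come unchanged from 17 because neither the C2–O1 nor the C3–O bond is touched, which matters at the cation-prone 4-methoxybenzylic C2, the anti array places the aryl group and O3 equatorial in the closing ring, and the transient C4 center vanishes. The step needs regioselective O-attack at C8a, secured by the inductively withdrawing C5 OMOM group that distorts the aryne and stabilises charge at C4a despite the C8 prenyl group, and it needs acyl capture in preference to protonation or retro-aldol cleavage, secured by the fully aprotic silyl ether format, the low stationary concentration of 18 under slow fluoride addition and the proximity of the activated alpha-alkoxy lactone.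

Step 8
Reactants: 23 the protected flavanonol
Product: 24 (2R,3R)-3,5,7-trihydroxy-2-[4-methoxy-3-(3-methylbut-2-enyl)phenyl]-8-(3-methylbut-2-enyl)chroman-4-one (target)
Conditions: 3 M aq HCl, MeOH, 45 °C
Reagents that add atoms: none
Why: Acid-catalysed acetal solvolysis removes both aryl MOM ethers and the mixed ketal at O3 in one operation under conditions commonly tolerated by prenylated flavanones, and C2 and C3 are not affected because neither enolisation nor C–O cleavage at these centers is involved.

Compound list
1 | phloroglucinol | Oc1cc(O)cc(O)c1 | starting material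
2 | 3,5-bis(methoxymethoxy)phenol | COCOc1cc(O)cc(OCOC)c1 | intermediate
3 | 3,5-bis(methoxymethoxy)phenyl N-isopropylcarbamate | CC(C)NC(=O)Oc1cc(OCOC)cc(OCOC)c1 | intermediate
4 | 3,5-bis(methoxymethoxy)phenyl N-(tert-butyldimethylsilyl)-N-isopropylcarbamate (in flask) | CC(C)N(C(=O)Oc1cc(OCOC)cc(OCOC)c1)[Si](C)(C)C(C)(C)C | intermediate
5 | 2-lithio derivative of 4 (in flask) | [Li]c1c(OCOC)cc(OCOC)cc1OC(=O)N(C(C)C)[Si](C)(C)C(C)(C)C | intermediate
6 | 2-trimethylsilyl derivative of 4 (in flask) | C[Si](C)(C)c1c(OCOC)cc(OCOC)cc1OC(=O)N(C(C)C)[Si](C)(C)C(C)(C)C | intermediate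
7 | 6-lithio derivative of 6 (in flask) | [Li]c1c(OCOC)cc(OCOC)c([Si](C)(C)C)c1OC(=O)N(C(C)C)[Si](C)(C)C(C)(C)C | intermediate
8 | 6-prenyl derivative of 6 (in flask) | CC(C)=CCc1c(OCOC)cc(OCOC)c([Si](C)(C)C)c1OC(=O)N(C(C)C)[Si](C)(C)C(C)(C)C | intermediate
9 | 3,5-bis(methoxymethoxy)-2-(3-methylbut-2-enyl)-6-(trimethylsilyl)phenyl N-isopropylcarbamate | CC(C)=CCc1c(OCOC)cc(OCOC)c([Si](C)(C)C)c1OC(=O)NC(C)C | intermediate
10 | 3,5-bis(methoxymethoxy)-2-(3-methylbut-2-enyl)-6-(trimethylsilyl)phenol (in flask) | CC(C)=CCc1c(OCOC)cc(OCOC)c([Si](C)(C)C)c1O | intermediate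
11 | 3,5-bis(methoxymethoxy)-2-(3-methylbut-2-enyl)-6-(trimethylsilyl)phenyl triflate | CC(C)=CCc1c(OCOC)cc(OCOC)c([Si](C)(C)C)c1OS(=O)(=O)C(F)(F)F | intermediate
12 | 3-bromo-4-methoxybenzaldehyde | COc1ccc(C=O)cc1Br | starting material
13 | 4-methoxy-3-(3-methylbut-2-enyl)benzaldehyde | COc1ccc(C=O)cc1CC=C(C)C | intermediate
14 | (5S,6S)-5,6-dimethoxy-5,6-dimethyl-1,4-dioxan-2-one | CO[C@@]1(C)OCC(=O)O[C@]1(C)OC | starting material
15 | lithium enolate of 14 (in flask) | CO[C@@]1(C)OC=C(O[Li])O[C@]1(C)OC | intermediate
16 | lithium anti aldolate (in flask) | CO[C@@]1(C)O[C@H]([C@H](O[Li])c2ccc(OC)c(CC=C(C)C)c2)C(=O)O[C@]1(C)OC | intermediate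
17 | (3R,5S,6S)-dioxanone carrying the (R)-aryl(trimethylsilyloxy)methyl group at C3 | CO[C@@]1(C)O[C@H]([C@H](O[Si](C)(C)C)c2ccc(OC)c(CC=C(C)C)c2)C(=O)O[C@]1(C)OC | intermediate
18 | C2 alkoxide from 17 (anion, Bu4N counter-ion, in flask) | CO[C@@]1(C)O[C@H]([C@H]([O-])c2ccc(OC)c(CC=C(C)C)c2)C(=O)O[C@]1(C)OC | intermediate
19 | 3,5-bis(methoxymethoxy)-6-(3-methylbut-2-enyl)benzyne, the aryne C4a≡C8a (in flask) | COCOC1=CC(OCOC)=C(CC=C(C)C)C#C1 | intermediate
20 | O1-arylated C4a carbanion (in flask) | CO[C@@]1(C)O[C@H]([C@H](Oc2[c-]c(OCOC)cc(OCOC)c2CC=C(C)C)c2ccc(OC)c(CC=C(C)C)c2)C(=O)O[C@]1(C)OC | intermediate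
21 | tricyclic C4 hemiketal alkoxide, C4 configuration undefined (in flask) | CO[C@@]1(C)O[C@@H]2[C@@H](c3ccc(OC)c(CC=C(C)C)c3)Oc3c(CC=C(C)C)c(OCOC)cc(OCOC)c3C2([O-])O[C@]1(C)OC | intermediate
22 | ring-opened chromanone with terminal hemiketal alkoxide (in flask) | COc1ccc([C@H]2Oc3c(CC=C(C)C)c(OCOC)cc(OCOC)c3C(=O)[C@@H]2O[C@](C)(OC)[C@@](C)(OC)[O-])cc1CC=C(C)C | intermediate
23 | (2R,3R)-3-{[(2S)-2-methoxy-3-oxobutan-2-yl]oxy}-5,7-bis(methoxymethoxy)-4'-methoxy-3',8-diprenylflavanone | COc1ccc([C@H]2Oc3c(CC=C(C)C)c(OCOC)cc(OCOC)c3C(=O)[C@@H]2O[C@](C)(OC)C(C)=O)cc1CC=C(C)C | intermediate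
24 | (2R,3R)-3,5,7-trihydroxy-4'-methoxy-3',8-diprenylflavanone | COc1ccc([C@H]2Oc3c(CC=C(C)C)c(O)cc(O)c3C(=O)[C@@H]2O)cc1CC=C(C)C | target

Total step count: 8. Longest linear sequence: 6 steps (1, 2, 3, 4, 7, 8).

Steps most likely to fail

Step 7. What may go wrong:
- The free alkoxide may undergo retro-aldol cleavage before it meets the aryne.
- The C4a carbanion may pick up a proton instead of attacking C4.
- The aryne may be consumed by the prenyl alkenes.
- The product may epimerise through base-induced reversible opening of ring C.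

The fallback sets out from 17 and 11 and comes back at 23. Compound 17 is desilylated with citric acid in MeOH to the free alcohol F1. F1 and 11 are combined under the known fluoride-induced O–H insertion of aliphatic alcohols into arynes (KF, 18-crown-6, THF, −20 °C). Here the carbanion is deliberately protonated, and the product is the aryl ether F2. LiOH (THF/H2O, 0 °C) opens the lactone, and the liberated hemiketal loses methanol to give the keto-ketal acid F3. 1-Chloro-N,N,2-trimethylpropenylamine converts it into the acid chloride F4. F4 closes the same C4–C4a bond by intramolecular Friedel–Crafts acylation of the phloroglucinol-type ring in (CF3)2CHOH/CH2Cl2 buffered with 2,6-di-tert-butylpyridine. Only C4a lies within reach of the acyl carbon.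

Step 3. What may go wrong:
- Alkylation of the doubly flanked aryllithium may be slow, which leaves time for carbamoyl migration (anionic ortho-Fries rearrangement).
- Prenyl bromide may be attacked at its tertiary end.
- Reagent carry-over in the single flask may blur the substitution pattern.

The fallback sets out from aryllithium 7 and comes back at 9. Compound 7 is quenched at −78 °C with I2, an essentially instantaneous trap, to the N-silyl aryl iodide F5. Work-up hydrolyses this to the iodo carbamate F6. Stille coupling of F6 with Bu3SnCH2CH=CMe2 (Pd(PPh3)4, CuI, DMF, 60 °C) then installs the prenyl group by cross-coupling instead of alkylation.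

Step 6. What may go wrong: the lithium aldolate may revert and equilibrate while it is being silylated, which erodes the anti selectivity at the carbinol center.

The fallback sets out from 13 and 14 and comes back at 17. The aldolate is quenched with AcOH at −78 °C, and the alcohol (F1 of the first fallback) is taken on together with its carbinol epimer F7. Dess–Martin oxidation of the mixture converges on the beta-keto lactone F8, whose C3 substituent stays equatorial on the diacetal chair. Asymmetric transfer hydrogenation with RuCl[(S,S)-TsDPEN](p-cymene) in HCO2H/Et3N sets the carbinol center under reagent control. TMSCl/imidazole then gives 17.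

Further compounds
F1 | step 7 | (3R,5S,6S)-3-{(R)-hydroxy[4-methoxy-3-(3-methylbut-2-enyl)phenyl]methyl}-5,6-dimethoxy-5,6-dimethyl-1,4-dioxan-2-one | CO[C@@]1(C)O[C@H]([C@H](O)c2ccc(OC)c(CC=C(C)C)c2)C(=O)O[C@]1(C)OC
F2 | step 7 | O-[3,5-bis(methoxymethoxy)-2-(3-methylbut-2-enyl)phenyl] ether of F1 | CO[C@@]1(C)O[C@H]([C@H](Oc2cc(OCOC)cc(OCOC)c2CC=C(C)C)c2ccc(OC)c(CC=C(C)C)c2)C(=O)O[C@]1(C)OC
F3 | step 7 | (2R,3R)-3-aryloxy-3-aryl-2-{[(2S)-2-methoxy-3-oxobutan-2-yl]oxy}propanoic acid | OC(=O)[C@H](O[C@](C)(OC)C(C)=O)[C@H](Oc1cc(OCOC)cc(OCOC)c1CC=C(C)C)c1ccc(OC)c(CC=C(C)C)c1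
F4 | step 7 | acid chloride of F3 | ClC(=O)[C@H](O[C@](C)(OC)C(C)=O)[C@H](Oc1cc(OCOC)cc(OCOC)c1CC=C(C)C)c1ccc(OC)c(CC=C(C)C)c1
F5 | step 3 | 2-iodo-3,5-bis(methoxymethoxy)-6-(trimethylsilyl)phenyl N-(tert-butyldimethylsilyl)-N-isopropylcarbamate | CC(C)N(C(=O)Oc1c(I)c(OCOC)cc(OCOC)c1[Si](C)(C)C)[Si](C)(C)C(C)(C)C
F6 | step 3 | 2-iodo-3,5-bis(methoxymethoxy)-6-(trimethylsilyl)phenyl N-isopropylcarbamate | CC(C)NC(=O)Oc1c(I)c(OCOC)cc(OCOC)c1[Si](C)(C)C
F7 | step 6 | (S)-carbinol epimer of F1 | CO[C@@]1(C)O[C@H]([C@@H](O)c2ccc(OC)c(CC=C(C)C)c2)C(=O)O[C@]1(C)OC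
F8 | step 6 | (3R,5S,6S)-5,6-dimethoxy-3-[4-methoxy-3-(3-methylbut-2-enyl)benzoyl]-5,6-dimethyl-1,4-dioxan-2-one | CO[C@@]1(C)O[C@H](C(=O)c2ccc(OC)c(CC=C(C)C)c2)C(=O)O[C@]1(C)OC
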